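The numbers of this flask were chosen freely; the rest is arithmetic.

I started from late times and asked how far this charge of J can carry E.

| setting | blue | violet |
|---|---|---|
| E | 0.18 M | 0.18 M |
| J | 0.198 M | 0.198 M |
| time | 10 s | 25 s |
    J + E.J → J.E.J (k1 = 0.419 M⁻¹ s⁻¹)
    J + J.E.J → G (k2 = 1.14 M⁻¹ s⁻¹)
    J.E.J → Z (k3 = 0.0337 s⁻¹)
    E + J → E.J (k4 = 0.620 M⁻¹ s⁻¹)
- which of these there is most of at the end, counted by the E in it, blue (G / E.J / E / J.E.J)
- which of these there is most of at the end, counted by the E in it, violet (G / E.J / E / J.E.J)
- final amount of the leader among these, as a percentage of the E charged, in blue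
- final amount of the leader among these, as a percentage of the E charged, in violet

Both flasks hold 1.10 equivalents of J on E, and the oddity is that J stands in excess and yet E should survive. Each E that passes E.J costs 2 J on the way to Z or 3 on the way to G, so I priced it at 2.50. I measured progress by exposure, the time integral of [J]: E falls exponentially in it with 0.620 M⁻¹ s⁻¹, and E.J follows, drained with 0.419 M⁻¹ s⁻¹.

First I ignored E.J, which left E at 56.0% and, at that exposure, E.J at 35.7%. Putting that E.J back at its price of one J gave 34.6% and 43.8%; another round gave 29.7% and 44.2%. So J is the limiting reagent by price, though not by count.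

[E] equals [E.J] at 1.40 M·s, the crossover exposure: E leads below it, E.J above it. There my budget put [J] at 50.8 mM. A straight fall of [J] from the charge to that value reaches the crossover at 11.2 s, later than blue's end and earlier than violet's. I committed to E at 44.0% in blue and E.J near 44.2% in violet.

The forecast gave E at 46.6% in blue, above my figure, and E.J at 44.1% in violet, where “J is nearly exhausted”.

The simulation gave E at 46.8% in blue and E.J at 44.0% in violet. In violet, E + J → E.J had 86% of its turnover behind it at 12.5 s, when E at 42.4% read an exposure of 1.38 M·s, close to the crossover, with E.J at 41.9%. In a neighbour of violet charged with 0.079 M of J, E at 65.2% read 0.690 M·s, less than the crossover, and E held the lead over E.J at 29.9%.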